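The route rests on cutting the C11–C12 bond of the cyclopentenone ring (prostanoid numbering: ester carbon C1, ring C8–C12, C9 the ketone). The feature exploited is the tertiary oxygenated C12 next to C11, a ring CH that can pass through the ketone level: together they are an acyloin. A chiral triazolylidene turns the C11 aldehyde of an achiral, open-chain keto aldehyde into an acyl anion equivalent that adds to the C12 ketone, so one operation forms the C11–C12 bond, the five-membered ring C8–C12 and the only stereocentre. The precursor carries C9 as a dioxolane and the complete (Z)-octenyl chain on the C12 ketone.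

Key step: step 10

Assumptions and remarks on the chemistry
- Positions are given in prostanoid numbering throughout (chain C1–C7, ring C8–C12, chain C13–C20).
- Assumption: the (5aS,10bR) triazolium salt is taken to give (S)-14. If a first run shows the opposite sense, its mirror image (5aR,10bS), made from the other enantiomer of cis-1-amino-2-indanol, is used and nothing else changes.
- Centres that are destroyed later are carried as mixtures: the carbinol carbon in 8–12, C11 in 15–17, C10/C11 in 19–21, C7/C8 in 26–27.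
- The descriptor at C12 changes from S (14–27) to R (28, 29) only because C8 becomes sp2 and gains priority. No bond to C12 is made or broken after step 10.
- Two design points guard the flanks of the key step. The 1,5-diol 12 is oxidised under Swern conditions, because stepwise oxidants would pass through a C11 lactol and over-oxidise it to the lactone. The secondary C11 hydroxyl is sulfonylated before C9 is unmasked (and again after bromide opening), because the tertiary C12 hydroxyl is also β to C9 through C8 and would otherwise compete in the loss of water.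

Step 1
Reactants: 1 dimethyl 3-oxopentanedioate; 2 ethane-1,2-diol
Product: 3 dimethyl 2,2'-(1,3-dioxolane-2,2-diyl)diacetate
Conditions: p-TsOH·H2O (cat.), toluene, reflux, Dean–Stark
Reagents that add atoms: none
Why: Acid-catalysed ketalisation with azeotropic removal of water masks the future C9 ketone at the outset, when the only other carbonyls are esters that do not ketalise.

Step 2
Reactants: 3 dimethyl 2,2'-(1,3-dioxolane-2,2-diyl)diacetate
Product: 4 2,2'-(1,3-dioxolane-2,2-diyl)di(ethan-1-ol)
Conditions: LiAlH4, THF, 0 °C → rt; Fieser work-up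
Reagents that add atoms: none
Why: Hydride reduction of both esters to primary alcohols leaves the ketal untouched and gives a symmetrical diol whose two ends become C11 and C12.

Step 3
Reactants: 4 2,2'-(1,3-dioxolane-2,2-diyl)di(ethan-1-ol)
Product: 5 2-[2-(2-{[tert-butyl(dimethyl)silyl]oxy}ethyl)-1,3-dioxolan-2-yl]ethan-1-ol
Conditions: NaH (1.0 equiv), THF, rt; TBSCl (1.0 equiv)
Reagents that add atoms: tert-butyl(chloro)dimethylsilane (TBSCl), CC(C)(C)[Si](C)(C)Cl
Why: O-Silylation of the sparingly soluble monosodium alkoxide of a symmetrical diol should stop at the mono-ether and so tells the future C11 end from the future C12 end.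

Step 4
Reactants: 5 2-[2-(2-{[tert-butyl(dimethyl)silyl]oxy}ethyl)-1,3-dioxolan-2-yl]ethan-1-ol
Product: 6 2-[2-(2-{[tert-butyl(dimethyl)silyl]oxy}ethyl)-1,3-dioxolan-2-yl]acetaldehyde
Conditions: Dess–Martin periodinane, pyridine, CH2Cl2, 0 °C → rt
Reagents that add atoms: none
Why: Dess–Martin oxidation of the single primary alcohol under buffered, non-aqueous conditions should give the β-ketal aldehyde without over-oxidation, silyl loss or opening of the dioxolane.

Step 5
Reactants: 6 2-[2-(2-{[tert-butyl(dimethyl)silyl]oxy}ethyl)-1,3-dioxolan-2-yl]acetaldehyde; 7 3-bromoprop-1-yne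
Product: 8 rac-1-[2-(2-{[tert-butyl(dimethyl)silyl]oxy}ethyl)-1,3-dioxolan-2-yl]pent-4-yn-2-ol
Conditions: Zn dust, THF, 0 °C → rt; aq. NH4Cl
Reagents that add atoms: none
Why: Barbier-type zinc propargylation runs through the allenylzinc bromide and an SE2' addition, so the unsubstituted reagent should give the homopropargylic alcohol; the new carbinol centre (future C12) is racemic and is erased by oxidation in step 9.

Step 6
Reactants: 8 rac-1-[2-(2-{[tert-butyl(dimethyl)silyl]oxy}ethyl)-1,3-dioxolan-2-yl]pent-4-yn-2-ol; 9 1-iodopentane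
Product: 10 rac-1-[2-(2-{[tert-butyl(dimethyl)silyl]oxy}ethyl)-1,3-dioxolan-2-yl]dec-4-yn-2-ol
Conditions: n-BuLi (2.2 equiv), THF, −78 °C; DMPU, then 9, −78 °C → rt
Reagents that add atoms: none
Why: Acetylide alkylation of the alkoxide–acetylide dianion by the primary iodide should occur on carbon, the lithium alkoxide being far the weaker nucleophile, and completes the C13–C20 chain.

Step 7
Reactants: 10 rac-1-[2-(2-{[tert-butyl(dimethyl)silyl]oxy}ethyl)-1,3-dioxolan-2-yl]dec-4-yn-2-ol
Product: 11 rac-(Z)-1-[2-(2-{[tert-butyl(dimethyl)silyl]oxy}ethyl)-1,3-dioxolan-2-yl]dec-4-en-2-ol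
Conditions: H2 (1 atm), Pd/CaCO3 poisoned with Pb(OAc)2 (Lindlar catalyst), quinoline, EtOAc, rt
Reagents that add atoms: none
Why: Lindlar semi-hydrogenation adds both hydrogens to one face of the alkyne and so sets the (Z) geometry of C14=C15.

Step 8
Reactants: 11 rac-(Z)-1-[2-(2-{[tert-butyl(dimethyl)silyl]oxy}ethyl)-1,3-dioxolan-2-yl]dec-4-en-2-ol
Product: 12 rac-(Z)-1-[2-(2-hydroxyethyl)-1,3-dioxolan-2-yl]dec-4-en-2-ol
Conditions: Bu4NF, THF, 0 °C → rt
Reagents that add atoms: none
Why: Fluoride desilylation frees the primary alcohol at a stage where no base-sensitive carbonyl is yet present.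

Step 9
Reactants: 12 rac-(Z)-1-[2-(2-hydroxyethyl)-1,3-dioxolan-2-yl]dec-4-en-2-ol
Product: 13 2-{2-[(Z)-2-oxodec-4-enyl]-1,3-dioxolan-2-yl}acetaldehyde
Conditions: (COCl)2, DMSO, CH2Cl2, −78 °C; i-Pr2NEt, −78 → −30 °C; cold pH 7 buffer; used at once
Reagents that add atoms: none
Why: In the Swern oxidation both hydroxyls become alkoxysulfonium ions before any carbonyl exists, so no C11 lactol can form and be over-oxidised, and the hindered amine at low temperature should leave the skipped C14=C15 alkene and the two β-ketal carbonyls alone.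

Step 10
Reactants: 13 2-{2-[(Z)-2-oxodec-4-enyl]-1,3-dioxolan-2-yl}acetaldehyde
Product: 14 (8S)-8-hydroxy-8-[(Z)-oct-2-enyl]-1,4-dioxaspiro[4.4]nonan-7-one
Conditions: (5aS,10bR)-2-(pentafluorophenyl)-5a,10b-dihydro-4H,6H-indeno[2,1-b][1,2,4]triazolo[4,3-d][1,4]oxazin-2-ium tetrafluoroborate (15 mol %), Et3N (15 mol %), toluene (0.02 M), rt
Reagents that add atoms: none
Why: Et3N frees the carbene, which adds to the unhindered C11 aldehyde; proton transfer gives the enaminol (acyl anion equivalent), this attacks the C12 ketone, and collapse of the adduct releases the carbene and leaves the C11 ketone beside the C12 tertiary alcohol. The closest known reaction type is the enantioselective intramolecular crossed aldehyde–ketone benzoin reaction of enolisable keto aldehydes with aminoindanol-derived triazolium salts. The cyclopentane ring C8–C12 closes in a 5-exo-trig mode, helped by the gem-disubstituted C9 ketal. C12, the only new stereocentre, is set by the catalyst alone: the indane wall shields one face of the enaminol and the hydrogen bond from the enaminol O–H to the C12 carbonyl oxygen fixes which ketone face is presented, the (S) sense being the stated assumption. The step needs cross-selectivity and must outrun enolate chemistry; only the aldehyde can form the enaminol and only the ketone sits five atoms away, while a catalyst-level charge of a weak amine should be too little to drive the six-membered aldol from C13, the shift of C14=C15 into conjugation or β-elimination of the ketal.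

Step 11
Reactants: 14 (8S)-8-hydroxy-8-[(Z)-oct-2-enyl]-1,4-dioxaspiro[4.4]nonan-7-one
Product: 15 (8S)-8-[(Z)-oct-2-enyl]-1,4-dioxaspiro[4.4]nonane-7,8-diol (both C7 epimers)
Conditions: NaBH4, MeOH, 0 °C
Reagents that add atoms: none
Why: Borohydride reduction of the C11 ketone should give the vicinal diol as a mixture of C11 epimers, which does not matter because C11 becomes sp2 in step 13.

Step 12
Reactants: 15 (8S)-8-[(Z)-oct-2-enyl]-1,4-dioxaspiro[4.4]nonane-7,8-diol
Product: 16 (8S)-8-hydroxy-8-[(Z)-oct-2-enyl]-1,4-dioxaspiro[4.4]nonan-7-yl methanesulfonate (both C7 epimers)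
Conditions: MsCl (1.1 equiv), Et3N, CH2Cl2, −20 °C
Reagents that add atoms: methanesulfonyl chloride, CS(=O)(=O)Cl
Why: Sulfonylation should select the secondary C11 hydroxyl over the hindered tertiary C12 hydroxyl, which makes C11–O the only leaving group although C12–O is also β to C9.

Step 13
Reactants: 16 (8S)-8-hydroxy-8-[(Z)-oct-2-enyl]-1,4-dioxaspiro[4.4]nonan-7-yl methanesulfonate
Product: 18 (4S)-4-hydroxy-4-[(Z)-oct-2-enyl]cyclopent-2-en-1-one, via β-mesyloxy ketone 17 (not isolated)
Conditions: aq. HCl (cat.), THF/H2O, rt; then Et3N, 0 °C → rt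
Reagents that add atoms: water, O
Why: Acid hydrolysis of the dioxolane unmasks the C9 ketone and the β-sulfonyloxy ketone then loses methanesulfonate by E1cB elimination through the C10 enolate, which should give only the C10=C11 enone and leave C12 untouched.

Step 14
Reactants: 18 (4S)-4-hydroxy-4-[(Z)-oct-2-enyl]cyclopent-2-en-1-one
Product: 19 (4S)-4-hydroxy-4-[(Z)-oct-2-enyl]-6-oxabicyclo[3.1.0]hexan-2-one (epoxide face not fixed)
Conditions: 30% aq. H2O2, NaOH (0.3 equiv), MeOH, −10 → 0 °C, short reaction time
Reagents that add atoms: hydrogen peroxide, OO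
Why: Weitz–Scheffer nucleophilic epoxidation attacks only the electron-poor C10=C11 bond and spares the isolated (Z)-alkene, and the cold, brief exposure to base is meant to keep the tertiary β-hydroxy ketone from retro-aldol opening.

Step 15
Reactants: 19 (4S)-4-hydroxy-4-[(Z)-oct-2-enyl]-6-oxabicyclo[3.1.0]hexan-2-one
Product: 22 (4S)-2-bromo-4-hydroxy-4-[(Z)-oct-2-enyl]cyclopent-2-en-1-one, via bromohydrin 20 (not isolated), via bromohydrin mesylate 21 (not isolated)
Conditions: LiBr, AcOH, THF, rt; crude, then MsCl (1.1 equiv), Et3N, CH2Cl2, −20 → 0 °C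
Reagents that add atoms: lithium bromide, [Li+].[Br-]
Why: Bromide should open the protonated epoxy ketone by SN2 attack at C10 (α to the carbonyl and remote from the quaternary C12), and selective mesylation of the secondary C11 hydroxyl followed by E1cB elimination then gives the 2-bromoenone, so bromine enters as a nucleophile and the isolated alkene never meets electrophilic bromine.

Step 16
Reactants: 23 methyl hex-5-enoate; 24 (E)-but-2-enal
Product: 25 methyl (E)-7-oxohept-5-enoate
Conditions: second-generation Grubbs catalyst RuCl2(=CHPh)(PCy3)(H2IMes) (2 mol %), 24 (5 equiv), CH2Cl2, 40 °C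
Reagents that add atoms: none
Why: Olefin cross-metathesis of a terminal alkene with an excess of an electron-poor enal should favour the cross product with (E) geometry, propene being lost.

Step 17
Reactants: 22 (4S)-2-bromo-4-hydroxy-4-[(Z)-oct-2-enyl]cyclopent-2-en-1-one; 25 methyl (E)-7-oxohept-5-enoate
Product: 26 methyl (E)-7-[(2S)-4-bromo-2-hydroxy-2-[(Z)-oct-2-enyl]-5-oxocyclopent-3-en-1-yl]-7-hydroxyhept-5-enoate (mixture at C7 and C8)
Conditions: LiN(i-Pr)2 (2.2 equiv), THF, −78 °C (22 added to the base); 25; AcOH, −78 °C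
Reagents that add atoms: none
Why: The alkoxide–enolate dianion, whose only enolisable position is C8, should undergo aldol addition to the aldehyde carbonyl of the enal (1,2-addition), the C12 alkoxide being unable to leave, and the new C7 and C8 centres are erased in step 18.

Step 18
Reactants: 26 methyl (E)-7-[(2S)-4-bromo-2-hydroxy-2-[(Z)-oct-2-enyl]-5-oxocyclopent-3-en-1-yl]-7-hydroxyhept-5-enoate
Product: 29 methyl (5E,7E)-7-[(2R)-2-acetoxy-4-bromo-2-[(Z)-oct-2-enyl]-5-oxocyclopent-3-en-1-ylidene]hept-5-enoate (the target), via C7 acetate 27 (not isolated), via 12-hydroxy dienone 28 (not isolated)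
Conditions: Ac2O (excess), DMAP, Et3N, CH2Cl2, 0 °C → rt
Reagents that add atoms: acetic anhydride, CC(=O)OC(C)=O
Why: The secondary allylic C7 hydroxyl is acetylated first and the β-acetoxy ketone eliminates by E1cB to the conjugated C7=C8 alkene, the (7E) isomer being expected as the more stable one with C6 turned away from the C9 carbonyl, after which DMAP-catalysed acetylation of the tertiary C12 hydroxyl should complete the target without touching the C12–O bond.

Compound list
1 | dimethyl 3-oxopentanedioate | COC(=O)CC(=O)CC(=O)OC | starting material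
2 | ethane-1,2-diol (ethylene glycol) | OCCO | starting material
3 | dimethyl 2,2'-(1,3-dioxolane-2,2-diyl)diacetate | COC(=O)CC1(CC(=O)OC)OCCO1 | intermediate
4 | 2,2'-(1,3-dioxolane-2,2-diyl)di(ethan-1-ol) | OCCC1(CCO)OCCO1 | intermediate
5 | 2-[2-(2-{[tert-butyl(dimethyl)silyl]oxy}ethyl)-1,3-dioxolan-2-yl]ethan-1-ol | CC(C)(C)[Si](C)(C)OCCC1(CCO)OCCO1 | intermediate
6 | 2-[2-(2-{[tert-butyl(dimethyl)silyl]oxy}ethyl)-1,3-dioxolan-2-yl]acetaldehyde | CC(C)(C)[Si](C)(C)OCCC1(CC=O)OCCO1 | intermediate
7 | 3-bromoprop-1-yne (propargyl bromide) | C#CCBr | starting material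
8 | rac-1-[2-(2-{[tert-butyl(dimethyl)silyl]oxy}ethyl)-1,3-dioxolan-2-yl]pent-4-yn-2-ol | C#CCC(O)CC1(CCO[Si](C)(C)C(C)(C)C)OCCO1 | intermediate
9 | 1-iodopentane | CCCCCI | starting material
10 | rac-1-[2-(2-{[tert-butyl(dimethyl)silyl]oxy}ethyl)-1,3-dioxolan-2-yl]dec-4-yn-2-ol | CCCCCC#CCC(O)CC1(CCO[Si](C)(C)C(C)(C)C)OCCO1 | intermediate
11 | rac-(Z)-1-[2-(2-{[tert-butyl(dimethyl)silyl]oxy}ethyl)-1,3-dioxolan-2-yl]dec-4-en-2-ol | CCCCC/C=C\CC(O)CC1(CCO[Si](C)(C)C(C)(C)C)OCCO1 | intermediate
12 | rac-(Z)-1-[2-(2-hydroxyethyl)-1,3-dioxolan-2-yl]dec-4-en-2-ol | CCCCC/C=C\CC(O)CC1(CCO)OCCO1 | intermediate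
13 | 2-{2-[(Z)-2-oxodec-4-enyl]-1,3-dioxolan-2-yl}acetaldehyde (achiral keto aldehyde) | CCCCC/C=C\CC(=O)CC1(CC=O)OCCO1 | intermediate
14 | (8S)-8-hydroxy-8-[(Z)-oct-2-enyl]-1,4-dioxaspiro[4.4]nonan-7-one | CCCCC/C=C\C[C@@]1(O)C(=O)CC2(C1)OCCO2 | intermediate
15 | (8S)-8-[(Z)-oct-2-enyl]-1,4-dioxaspiro[4.4]nonane-7,8-diol, both C7 epimers | CCCCC/C=C\C[C@@]1(O)C(O)CC2(C1)OCCO2 | intermediate
16 | (8S)-8-hydroxy-8-[(Z)-oct-2-enyl]-1,4-dioxaspiro[4.4]nonan-7-yl methanesulfonate, both C7 epimers | CCCCC/C=C\C[C@@]1(O)C(OS(C)(=O)=O)CC2(C1)OCCO2 | intermediate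
17 | (2S)-2-hydroxy-2-[(Z)-oct-2-enyl]-4-oxocyclopentyl methanesulfonate, both C1 epimers | CCCCC/C=C\C[C@@]1(O)C(OS(C)(=O)=O)CC(=O)C1 | intermediate (not isolated)
18 | (4S)-4-hydroxy-4-[(Z)-oct-2-enyl]cyclopent-2-en-1-one | CCCCC/C=C\C[C@@]1(O)C=CC(=O)C1 | intermediate
19 | (4S)-4-hydroxy-4-[(Z)-oct-2-enyl]-6-oxabicyclo[3.1.0]hexan-2-one, epoxide face not fixed | CCCCC/C=C\C[C@@]1(O)C2OC2C(=O)C1 | intermediate
20 | (4S)-2-bromo-3,4-dihydroxy-4-[(Z)-oct-2-enyl]cyclopentan-1-one | CCCCC/C=C\C[C@@]1(O)C(O)C(Br)C(=O)C1 | intermediate (not isolated)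
21 | (2S)-5-bromo-2-hydroxy-2-[(Z)-oct-2-enyl]-4-oxocyclopentyl methanesulfonate | CCCCC/C=C\C[C@@]1(O)C(OS(C)(=O)=O)C(Br)C(=O)C1 | intermediate (not isolated)
22 | (4S)-2-bromo-4-hydroxy-4-[(Z)-oct-2-enyl]cyclopent-2-en-1-one | CCCCC/C=C\C[C@@]1(O)C=C(Br)C(=O)C1 | intermediate
23 | methyl hex-5-enoate | COC(=O)CCCC=C | starting material
24 | (E)-but-2-enal (crotonaldehyde) | C/C=C/C=O | starting material
25 | methyl (E)-7-oxohept-5-enoate | COC(=O)CCC/C=C/C=O | intermediate
26 | methyl (E)-7-[(2S)-4-bromo-2-hydroxy-2-[(Z)-oct-2-enyl]-5-oxocyclopent-3-en-1-yl]-7-hydroxyhept-5-enoate, mixture at C7 and C8 | CCCCC/C=C\C[C@@]1(O)C=C(Br)C(=O)C1C(O)/C=C/CCCC(=O)OC | intermediate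
27 | methyl (E)-7-acetoxy-7-[(2S)-4-bromo-2-hydroxy-2-[(Z)-oct-2-enyl]-5-oxocyclopent-3-en-1-yl]hept-5-enoate | CCCCC/C=C\C[C@@]1(O)C=C(Br)C(=O)C1C(OC(C)=O)/C=C/CCCC(=O)OC | intermediate (not isolated)
28 | methyl (5E,7E)-7-[(2R)-4-bromo-2-hydroxy-2-[(Z)-oct-2-enyl]-5-oxocyclopent-3-en-1-ylidene]hept-5-enoate | CCCCC/C=C\C[C@@]1(O)C=C(Br)C(=O)/C1=C/C=C/CCCC(=O)OC | intermediate (not isolated)
29 | methyl (5E,7E)-7-[(2R)-2-acetoxy-4-bromo-2-[(Z)-oct-2-enyl]-5-oxocyclopent-3-en-1-ylidene]hept-5-enoate | CCCCC/C=C\C[C@@]1(OC(C)=O)C=C(Br)C(=O)/C1=C/C=C/CCCC(=O)OC | target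

Total step count: 18. Longest linear sequence: 17 (steps 1–15, 17 and 18; step 16 is a one-step side branch).

Steps most likely to fail

1. Step 10. What may go wrong: poor facial selectivity at a ketone flanked by two methylene groups, or loss of material to base-mediated six-membered aldol closure from C13 and to migration of C14=C15 into conjugation before the carbene closes the ring. Fallback, setting out from 13 and returning at 18: SmI2 in THF with t-BuOH at −78 °C should close the same C11–C12 bond by ketyl–carbonyl (pinacol) coupling, with no base present, and give the racemic cis-diol F1. Esterification of its secondary hydroxyl with (S)-2-methoxy-2-phenylacetic acid (DCC, DMAP, CH2Cl2) gives the ester F2 and its diastereomer F3, which are separated by chromatography. The configuration at C11, and through the cis relation at C12, is read from the 1H NMR shift differences of the two esters. F2 is treated with aq. HCl in THF to give the β-acyloxy ketone F4, which on addition of DBU loses the carboxylate by E1cB elimination and gives 18. The resolving ester thus also serves as the C11 leaving group.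

2. Step 9. What may go wrong: shift of the skipped alkene into conjugation with the new C12 ketone, or β-elimination that opens the ketal, during the amine stage of the oxidation. Fallback, setting out from 11 and returning at 13: Dess–Martin oxidation of the secondary alcohol of 11 (pyridine buffer, CH2Cl2) gives the keto silyl ether F5; HF·pyridine in THF/pyridine removes the silyl group and gives the hydroxy ketone F6, which rests partly as a cyclic hemiketal that cannot be over-oxidised; a second Dess–Martin oxidation gives 13. No base stronger than pyridine is used, and the ketone is installed before the aldehyde so that no oxidisable lactol can form.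

3. Step 18. What may go wrong: poor control of the C7=C8 geometry in the elimination, or slow acetylation of the hindered tertiary hydroxyl in the same flask. Fallback, setting out from 26 and returning at 29: MsCl and Et3N in CH2Cl2 at −20 °C convert the secondary allylic hydroxyl into the C7 mesylate F7, which eliminates in the flask to the hydroxy dienone 28, now isolated. It is separated from the (5E,7Z) isomer F8, and F8 is equilibrated with a trace of I2 in CH2Cl2 under daylight and recycled, so the geometry is set under thermodynamic control. Pure 28 is then acetylated with Ac2O and DMAP to 29.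

Further compounds
F1 | step 10 | rac-(7R*,8S*)-8-[(Z)-oct-2-enyl]-1,4-dioxaspiro[4.4]nonane-7,8-diol (racemic cis-diol, one enantiomer drawn) | CCCCC/C=C\C[C@@]1(O)[C@H](O)CC2(C1)OCCO2
F2 | step 10 | (7R,8S)-8-hydroxy-8-[(Z)-oct-2-enyl]-1,4-dioxaspiro[4.4]nonan-7-yl (2S)-2-methoxy-2-phenylacetate | CCCCC/C=C\C[C@@]1(O)[C@H](OC(=O)[C@@H](OC)c3ccccc3)CC2(C1)OCCO2
F3 | step 10 | (7S,8R)-8-hydroxy-8-[(Z)-oct-2-enyl]-1,4-dioxaspiro[4.4]nonan-7-yl (2S)-2-methoxy-2-phenylacetate | CCCCC/C=C\C[C@]1(O)[C@@H](OC(=O)[C@@H](OC)c3ccccc3)CC2(C1)OCCO2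
F4 | step 10 | (1R,2S)-2-hydroxy-2-[(Z)-oct-2-enyl]-4-oxocyclopentyl (2S)-2-methoxy-2-phenylacetate | CCCCC/C=C\C[C@@]1(O)[C@H](OC(=O)[C@@H](OC)c2ccccc2)CC(=O)C1
F5 | step 9 | (Z)-1-[2-(2-{[tert-butyl(dimethyl)silyl]oxy}ethyl)-1,3-dioxolan-2-yl]dec-4-en-2-one | CCCCC/C=C\CC(=O)CC1(CCO[Si](C)(C)C(C)(C)C)OCCO1
F6 | step 9 | (Z)-1-[2-(2-hydroxyethyl)-1,3-dioxolan-2-yl]dec-4-en-2-one | CCCCC/C=C\CC(=O)CC1(CCO)OCCO1
F7 | step 18 | methyl (E)-7-[(2S)-4-bromo-2-hydroxy-2-[(Z)-oct-2-enyl]-5-oxocyclopent-3-en-1-yl]-7-(methanesulfonyloxy)hept-5-enoate | CCCCC/C=C\C[C@@]1(O)C=C(Br)C(=O)C1C(OS(C)(=O)=O)/C=C/CCCC(=O)OC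
F8 | step 18 | methyl (5E,7Z)-7-[(2R)-4-bromo-2-hydroxy-2-[(Z)-oct-2-enyl]-5-oxocyclopent-3-en-1-ylidene]hept-5-enoate | CCCCC/C=C\C[C@@]1(O)C=C(Br)C(=O)\C1=C/C=C/CCCC(=O)OC
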